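**Retrosynthetic overview**
1. Target 36 ⇒ C6 alcohol 30 + (2R,3R)-epoxyangelic acid 34 (late Yamaguchi esterification; 34 from angelic acid by Sharpless epoxidation).
2. Furanone ring (formed last) ⇒ gold-catalysed 5-endo cyclisation of the C10 hydroxyl onto the macrocyclic ynone 28.
3. Ten-membered carbocycle (formed second) ⇒ intramolecular Nozaki–Hiyama–Kishi closure of C1–C2 in iodoalkyne aldehyde 26.
4. Key fragment union C6–C7 ⇒ zinc Barbier allylation of (Z)-enynal 18 by bromomethyl butenolide 14; the lactone ring (formed first, by ring-closing metathesis) steers C7, and C6 is then inverted by a Mitsunobu reaction.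
5. 14 ⇒ (S)-lactic acid (Seebach alkylation sets C10) plus a hydrolytic kinetic resolution (sets C8); 18 ⇒ commercial (Z)-3-methylpent-2-en-4-yn-1-ol.

Assumption: positions carry germacrane labels (C1 ketone, C2=C3 furanone alkene, C4=C5 Z-alkene, C6 ester carbinol, C7, C8 lactone carbinol, C9 CH2, C10 quaternary carbon, C11–C13 methylene lactone); the target is read as (6S,7R,8S,10R) with a (2R,3R)-2,3-epoxy-2-methylbutanoate on O6.

**Route**

Step 1
Reactants: 1 (S)-lactic acid; 2 pivalaldehyde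
Product: 3 (2S,5S)-2-tert-butyl-5-methyl-1,3-dioxolan-4-one
Conditions: TsOH·H2O (cat.), H2SO4 (cat.), pentane, reflux, Dean–Stark; recrystallisation (pentane/Et2O, −78 °C)
Reagents that add atoms: none
Why: Acid-catalysed acetalisation (Seebach self-regeneration of stereocentres) gives mainly the cis acetal, purified by crystallisation, so the acetal centre is set relative to the lactate centre.

Step 2
Reactants: 3 (2S,5S)-2-tert-butyl-5-methyl-1,3-dioxolan-4-one; 4 allyl bromide
Product: 6 (2S,5R)-2-tert-butyl-5-methyl-5-(prop-2-en-1-yl)-1,3-dioxolan-4-one, via lithium enolate 5 (not isolated)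
Conditions: LiN(iPr)2, THF, −78 °C; then 4, −78 → −20 °C
Reagents that add atoms: none
Why: Seebach enolate alkylation occurs anti to the tert-butyl group, so allyl replaces H with retention and fixes the quaternary centre that becomes C10.

Step 3
Reactants: 6 (2S,5R)-2-tert-butyl-5-methyl-5-(prop-2-en-1-yl)-1,3-dioxolan-4-one
Product: 7 (2R)-2-methylpent-4-ene-1,2-diol
Conditions: LiAlH4, Et2O, 0 °C → rt; Fieser work-up
Reagents that add atoms: none
Why: Hydride reduction of the lactone-acetal releases the primary/tertiary 1,2-diol without touching the quaternary centre.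

Step 4
Reactants: 7 (2R)-2-methylpent-4-ene-1,2-diol
Product: 8 (4R)-2,2,4-trimethyl-4-(prop-2-en-1-yl)-1,3-dioxolane
Conditions: 2,2-dimethoxypropane, PPTS (cat.), CH2Cl2, rt
Reagents that add atoms: 2,2-dimethoxypropane, COC(C)(C)OC
Why: Acid-catalysed transketalisation protects the 1,2-diol as its acetonide.

Step 5
Reactants: 8 (4R)-2,2,4-trimethyl-4-(prop-2-en-1-yl)-1,3-dioxolane
Product: 9 (4R)-2,2,4-trimethyl-4-(oxiran-2-ylmethyl)-1,3-dioxolane (1:1 mixture of oxirane epimers)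
Conditions: mCPBA, CH2Cl2, 0 °C → rt
Reagents that add atoms: mCPBA (3-chloroperoxybenzoic acid), OOC(=O)c1cccc(Cl)c1
Why: Prilezhaev epoxidation of the terminal alkene is dependable but unselective next to the remote quaternary centre, so both oxirane epimers form.

Step 6
Reactants: 9 (4R)-2,2,4-trimethyl-4-(oxiran-2-ylmethyl)-1,3-dioxolane (epimer mixture)
Product: 10 (4R)-2,2,4-trimethyl-4-{[(2S)-oxiran-2-yl]methyl}-1,3-dioxolane
Conditions: (S,S)-(salen)Co(OAc) [salen = N,N′-bis(3,5-di-tert-butylsalicylidene)cyclohexane-1,2-diaminate; trivalent cobalt] (1 mol %), H2O (0.55 equiv), THF, 0 °C → rt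
Reagents that add atoms: none
Why: Jacobsen hydrolytic kinetic resolution: the (S,S) catalyst hydrolyses the (2R)-oxirane epimer and leaves the (2S) epimer, which carries the C8 configuration (at most half of the material).

Step 7
Reactants: 10 (4R)-2,2,4-trimethyl-4-{[(2S)-oxiran-2-yl]methyl}-1,3-dioxolane
Product: 11 (2S)-1-[(4R)-2,2,4-trimethyl-1,3-dioxolan-4-yl]but-3-en-2-ol
Conditions: Me3S+ I− (3 equiv), n-BuLi (2.9 equiv), THF, −10 °C → rt
Reagents that add atoms: trimethylsulfonium iodide, C[S+](C)C.[I-]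
Why: Epoxide homologation with dimethylsulfonium methylide (attack at the terminal carbon, then ylide-induced loss of Me2S) gives the allylic alcohol with the C8–O bond and configuration untouched.

Step 8
Reactants: 11 (2S)-1-[(4R)-2,2,4-trimethyl-1,3-dioxolan-4-yl]but-3-en-2-ol; 12 2-(bromomethyl)prop-2-enoic acid
Product: 13 (2S)-1-[(4R)-2,2,4-trimethyl-1,3-dioxolan-4-yl]but-3-en-2-yl 2-(bromomethyl)prop-2-enoate
Conditions: DCC, DMAP (cat.), CH2Cl2, 0 °C
Reagents that add atoms: none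
Why: Steglich esterification of the secondary allylic alcohol touches no stereocentre.

Step 9
Reactants: 13 (2S)-1-[(4R)-2,2,4-trimethyl-1,3-dioxolan-4-yl]but-3-en-2-yl 2-(bromomethyl)prop-2-enoate
Product: 14 (5S)-3-(bromomethyl)-5-{[(4R)-2,2,4-trimethyl-1,3-dioxolan-4-yl]methyl}furan-2(5H)-one
Conditions: (H2IMes)(PCy3)Cl2Ru=CHPh (second-generation Grubbs catalyst, 5 mol %), CH2Cl2 (0.01 M), 40 °C
Reagents that add atoms: none
Why: Ring-closing metathesis of the acrylate and vinyl groups closes the butenolide (first ring) with loss of ethene.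

Step 10
Reactants: 15 (2Z)-3-methylpent-2-en-4-yn-1-ol
Product: 17 (2Z)-3-methyl-5-(trimethylsilyl)pent-2-en-4-yn-1-ol, via bis(trimethylsilyl) intermediate 16 (not isolated)
Conditions: n-BuLi (2.1 equiv), THF, −78 °C; Me3SiCl (2.2 equiv), → rt; then 1 M HCl, rt
Reagents that add atoms: chlorotrimethylsilane, C[Si](C)(C)Cl
Why: Dianion silylation followed by selective acidic cleavage of the labile O–Si bond masks the alkyne C–H and leaves the (Z)-alkene untouched.

Step 11
Reactants: 17 (2Z)-3-methyl-5-(trimethylsilyl)pent-2-en-4-yn-1-ol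
Product: 18 (2Z)-3-methyl-5-(trimethylsilyl)pent-2-en-4-ynal
Conditions: MnO2 (activated, excess), CH2Cl2, rt, dark
Reagents that add atoms: none
Why: Allylic oxidation with MnO2 is neutral and mild, so the (Z)-enal forms without isomerisation.

Step 12
Reactants: 14 (5S)-3-(bromomethyl)-5-{[(4R)-2,2,4-trimethyl-1,3-dioxolan-4-yl]methyl}furan-2(5H)-one; 18 (2Z)-3-methyl-5-(trimethylsilyl)pent-2-en-4-ynal
Product: 20 (4S,5S)-4-[(1R,2Z)-1-hydroxy-3-methyl-5-(trimethylsilyl)pent-2-en-4-yn-1-yl]-3-methylidene-5-{[(4R)-2,2,4-trimethyl-1,3-dioxolan-4-yl]methyl}oxolan-2-one, via allylzinc bromide 19 (not isolated)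
Conditions: Zn dust, THF/sat. aq. NH4Cl (2:1), 0 °C → rt
Reagents that add atoms: none
Why: Barbier-type carbonyl allylation: the allylzinc reacts at its γ-carbon (C7) through a closed chair (Zimmerman–Traxler) transition state, anti to the C8 side chain of the butenolide (4,5-trans, C7 set), and because the γ-substituent is locked trans to the CH2Zn group the carbinol forms with anti selectivity (C6 as the 1R epimer).

Step 13
Reactants: 20 (4S,5S)-4-[(1R,2Z)-1-hydroxy-3-methyl-5-(trimethylsilyl)pent-2-en-4-yn-1-yl]-3-methylidene-5-{[(4R)-2,2,4-trimethyl-1,3-dioxolan-4-yl]methyl}oxolan-2-one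
Product: 21 (1S,2Z)-3-methyl-1-[(2S,3R)-4-methylidene-5-oxo-2-{[(4R)-2,2,4-trimethyl-1,3-dioxolan-4-yl]methyl}oxolan-3-yl]-5-(trimethylsilyl)pent-2-en-4-yn-1-yl chloroacetate
Conditions: ClCH2CO2H, PPh3, DIAD, toluene, 0 °C → rt
Reagents that add atoms: chloroacetic acid, OC(=O)CCl
Why: Mitsunobu reaction: SN2 displacement of the activated allylic alcohol by chloroacetate inverts C6 to the configuration required in the target.

Step 14
Reactants: 21 (1S,2Z)-3-methyl-1-[(2S,3R)-4-methylidene-5-oxo-2-{[(4R)-2,2,4-trimethyl-1,3-dioxolan-4-yl]methyl}oxolan-3-yl]-5-(trimethylsilyl)pent-2-en-4-yn-1-yl chloroacetate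
Product: 22 (4S,5S)-4-[(1S,2Z)-1-hydroxy-3-methyl-5-(trimethylsilyl)pent-2-en-4-yn-1-yl]-3-methylidene-5-{[(4R)-2,2,4-trimethyl-1,3-dioxolan-4-yl]methyl}oxolan-2-one
Conditions: NaHCO3 (cat.), MeOH, 0 °C → rt
Reagents that add atoms: none
Why: Bicarbonate-catalysed methanolysis cleaves the activated chloroacetate far faster than the lactone, methylene lactone or alkynylsilane react, releasing the (1S) alcohol.

Step 15
Reactants: 22 (4S,5S)-4-[(1S,2Z)-1-hydroxy-3-methyl-5-(trimethylsilyl)pent-2-en-4-yn-1-yl]-3-methylidene-5-{[(4R)-2,2,4-trimethyl-1,3-dioxolan-4-yl]methyl}oxolan-2-one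
Product: 23 (4R,5S)-4-[(1S,2Z)-1-{[tert-butyl(dimethyl)silyl]oxy}-3-methyl-5-(trimethylsilyl)pent-2-en-4-yn-1-yl]-3-methylidene-5-{[(4R)-2,2,4-trimethyl-1,3-dioxolan-4-yl]methyl}oxolan-2-one
Conditions: TBSOTf, 2,6-lutidine, CH2Cl2, −78 °C
Reagents that add atoms: tert-butyldimethylsilyl trifluoromethanesulfonate, CC(C)(C)[Si](C)(C)OS(=O)(=O)C(F)(F)F
Why: Silylation with the silyl triflate protects the hindered allylic alcohol for the oxidations ahead (the C7 descriptor changes only through CIP priority).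

Step 16
Reactants: 23 (4R,5S)-4-[(1S,2Z)-1-{[tert-butyl(dimethyl)silyl]oxy}-3-methyl-5-(trimethylsilyl)pent-2-en-4-yn-1-yl]-3-methylidene-5-{[(4R)-2,2,4-trimethyl-1,3-dioxolan-4-yl]methyl}oxolan-2-one
Product: 24 (4R,5S)-4-[(1S,2Z)-1-{[tert-butyl(dimethyl)silyl]oxy}-3-methyl-5-(trimethylsilyl)pent-2-en-4-yn-1-yl]-5-[(2R)-2,3-dihydroxy-2-methylpropyl]-3-methylideneoxolan-2-one
Conditions: AcOH/THF/H2O (3:1:1), 40 °C
Reagents that add atoms: none
Why: Mild aqueous acid hydrolyses the terminal acetonide while the secondary TBS ether, the lactone and the alkynylsilane survive.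

Step 17
Reactants: 24 (4R,5S)-4-[(1S,2Z)-1-{[tert-butyl(dimethyl)silyl]oxy}-3-methyl-5-(trimethylsilyl)pent-2-en-4-yn-1-yl]-5-[(2R)-2,3-dihydroxy-2-methylpropyl]-3-methylideneoxolan-2-one
Product: 25 (4R,5S)-4-[(1S,2Z)-1-{[tert-butyl(dimethyl)silyl]oxy}-5-iodo-3-methylpent-2-en-4-yn-1-yl]-5-[(2R)-2,3-dihydroxy-2-methylpropyl]-3-methylideneoxolan-2-one
Conditions: N-iodosuccinimide, AgNO3 (10 mol %), DMF, rt, dark
Reagents that add atoms: N-iodosuccinimide, O=C1CCC(=O)N1I
Why: Silver-catalysed iododesilylation converts the alkynylsilane directly into the 1-iodoalkyne needed for ring closure.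

Step 18
Reactants: 25 (4R,5S)-4-[(1S,2Z)-1-{[tert-butyl(dimethyl)silyl]oxy}-5-iodo-3-methylpent-2-en-4-yn-1-yl]-5-[(2R)-2,3-dihydroxy-2-methylpropyl]-3-methylideneoxolan-2-one
Product: 26 (2R)-3-{(2S,3R)-3-[(1S,2Z)-1-{[tert-butyl(dimethyl)silyl]oxy}-5-iodo-3-methylpent-2-en-4-yn-1-yl]-4-methylidene-5-oxooxolan-2-yl}-2-hydroxy-2-methylpropanal
Conditions: SO3·pyridine, DMSO, i-Pr2NEt, CH2Cl2, 0 °C; used at once
Reagents that add atoms: none
Why: Parikh–Doering oxidation converts only the primary alcohol (the tertiary one cannot react and diol cleavage is avoided) into an aldehyde that has no α-hydrogen.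

Step 19
Reactants: 26 (2R)-3-{(2S,3R)-3-[(1S,2Z)-1-{[tert-butyl(dimethyl)silyl]oxy}-5-iodo-3-methylpent-2-en-4-yn-1-yl]-4-methylidene-5-oxooxolan-2-yl}-2-hydroxy-2-methylpropanal
Product: 27 macrocyclic propargylic diol: 6-O-TBS-1,10-dihydroxygermacra-4(Z),11(13)-dien-2-yn-12,8-olide (C6, C7, C8, C10 as in the target; both C1 epimers)
Conditions: CrCl2 (10 equiv), NiCl2 (2 mol %), THF/DMF (4:1), 0.002 M, slow addition, rt
Reagents that add atoms: none
Why: Intramolecular Nozaki–Hiyama–Kishi reaction: the alkynylchromium formed from the iodoalkyne adds to the aldehyde under high dilution to close the ten-membered ring (second ring), and the C1 carbinol mixture is erased in the next step.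

Step 20
Reactants: 27 macrocyclic propargylic diol (C1 epimers)
Product: 28 macrocyclic hydroxy ynone: 6-O-TBS-10-hydroxy-1-oxogermacra-4(Z),11(13)-dien-2-yn-12,8-olide
Conditions: Dess–Martin periodinane, CH2Cl2, 0 °C → rt
Reagents that add atoms: none
Why: Dess–Martin oxidation of the secondary propargylic alcohol gives the ynone, while the tertiary alcohol and the silyl ether are inert.

Step 21
Reactants: 28 macrocyclic hydroxy ynone
Product: 29 6-O-TBS ether of the deacyl target (3(2H)-furanone formed; C6, C7, C8, C10 as in the target)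
Conditions: [(4-CF3C6H4)3P]AuCl (5 mol %), AgOTf (5 mol %), toluene, rt
Reagents that add atoms: none
Why: Gold-catalysed 5-endo-dig hydroalkoxylation of the γ-hydroxy ynone closes the 3(2H)-furanone (third ring) without touching any stereocentre.

Step 22
Reactants: 29 6-O-TBS ether of the deacyl target
Product: 30 deacyl target: 6-hydroxy-1-oxo-3,10-epoxygermacra-2,4(Z),11(13)-trien-12,8-olide (all centres spatially as in the target)
Conditions: HF·pyridine, pyridine, THF, 0 °C → rt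
Reagents that add atoms: none
Why: Buffered fluoride desilylation frees the C6 alcohol without harming the methylene lactone or the furanone.

Step 23
Reactants: 31 angelic acid [(2Z)-2-methylbut-2-enoic acid]
Product: 32 (2Z)-2-methylbut-2-en-1-ol
Conditions: LiAlH4, Et2O, 0 °C
Reagents that add atoms: none
Why: Hydride reduction of the acid gives the allylic alcohol with the (Z) geometry retained.

Step 24
Reactants: 32 (2Z)-2-methylbut-2-en-1-ol
Product: 33 [(2S,3R)-2,3-dimethyloxiran-2-yl]methanol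
Conditions: Ti(OiPr)4 (10 mol %), L-(+)-diethyl tartrate (12 mol %), t-BuOOH, 4 Å MS, CH2Cl2, −20 °C
Reagents that add atoms: tert-butyl hydroperoxide, CC(C)(C)OO
Why: Sharpless asymmetric epoxidation: the L-(+)-tartrate catalyst delivers oxygen to one face of the (Z)-allylic alcohol and sets both epoxide centres, the cis relation following from the alkene geometry.

Step 25
Reactants: 33 [(2S,3R)-2,3-dimethyloxiran-2-yl]methanol
Product: 34 (2R,3R)-2,3-dimethyloxirane-2-carboxylic acid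
Conditions: RuCl3·xH2O (2 mol %), NaIO4, MeCN/EtOAc/H2O, rt
Reagents that add atoms: water, O
Why: Ruthenium tetroxide oxidation (Sharpless conditions) takes the primary alcohol to the acid without opening the epoxide, and the C2 descriptor becomes R only through the priority change.

Step 26
Reactants: 34 (2R,3R)-2,3-dimethyloxirane-2-carboxylic acid; 30 deacyl target
Product: 36 target CNP0258430.3 [6-O-((2R,3R)-2,3-epoxy-2-methylbutanoyl) derivative of 30], via mixed anhydride 35 (not isolated)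
Conditions: 2,4,6-trichlorobenzoyl chloride, Et3N, THF, rt; then 30, DMAP, toluene, rt
Reagents that add atoms: none
Why: Yamaguchi esterification acylates the hindered C6 alcohol with retention, and the acid has no α-hydrogen that could epimerise.

**Compound list**
1 | (S)-lactic acid | C[C@H](O)C(=O)O | starting material
2 | pivalaldehyde | CC(C)(C)C=O | starting material
3 | (2S,5S)-2-tert-butyl-5-methyl-1,3-dioxolan-4-one | C[C@@H]1O[C@H](C(C)(C)C)OC1=O | intermediate
4 | allyl bromide | C=CCBr | starting material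
5 | lithium enolate of 3 (acetal centre unchanged) | [Li+].[O-]C1=C(C)O[C@H](C(C)(C)C)O1 | intermediate (not isolated)
6 | (2S,5R)-2-tert-butyl-5-methyl-5-(prop-2-en-1-yl)-1,3-dioxolan-4-one | C=CC[C@@]1(C)O[C@H](C(C)(C)C)OC1=O | intermediate
7 | (2R)-2-methylpent-4-ene-1,2-diol | C=CC[C@@](C)(O)CO | intermediate
8 | (4R)-2,2,4-trimethyl-4-(prop-2-en-1-yl)-1,3-dioxolane | C=CC[C@]1(C)COC(C)(C)O1 | intermediate
9 | (4R)-2,2,4-trimethyl-4-(oxiran-2-ylmethyl)-1,3-dioxolane, 1:1 oxirane epimers | C1OC1C[C@]2(C)COC(C)(C)O2 | intermediate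
10 | (4R)-2,2,4-trimethyl-4-{[(2S)-oxiran-2-yl]methyl}-1,3-dioxolane | C1O[C@H]1C[C@]2(C)COC(C)(C)O2 | intermediate
11 | (2S)-1-[(4R)-2,2,4-trimethyl-1,3-dioxolan-4-yl]but-3-en-2-ol | C=C[C@@H](O)C[C@]1(C)COC(C)(C)O1 | intermediate
12 | 2-(bromomethyl)prop-2-enoic acid | C=C(CBr)C(=O)O | starting material
13 | (2S)-1-[(4R)-2,2,4-trimethyl-1,3-dioxolan-4-yl]but-3-en-2-yl 2-(bromomethyl)prop-2-enoate | C=C[C@@H](OC(=O)C(=C)CBr)C[C@]1(C)COC(C)(C)O1 | intermediate
14 | (5S)-3-(bromomethyl)-5-{[(4R)-2,2,4-trimethyl-1,3-dioxolan-4-yl]methyl}furan-2(5H)-one | BrCC1=C[C@H](C[C@]2(C)COC(C)(C)O2)OC1=O | intermediate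
15 | (2Z)-3-methylpent-2-en-4-yn-1-ol | C#C/C(C)=C\CO | starting material
16 | trimethyl{[(2Z)-3-methyl-5-(trimethylsilyl)pent-2-en-4-yn-1-yl]oxy}silane | C[Si](C)(C)C#C/C(C)=C\CO[Si](C)(C)C | intermediate (not isolated)
17 | (2Z)-3-methyl-5-(trimethylsilyl)pent-2-en-4-yn-1-ol | C[Si](C)(C)C#C/C(C)=C\CO | intermediate
18 | (2Z)-3-methyl-5-(trimethylsilyl)pent-2-en-4-ynal | C[Si](C)(C)C#C/C(C)=C\C=O | intermediate
19 | allylzinc bromide derived from 14 (BrZn on the exocyclic CH2) | Br[Zn]CC1=C[C@H](C[C@]2(C)COC(C)(C)O2)OC1=O | intermediate (not isolated)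
20 | (4S,5S)-4-[(1R,2Z)-1-hydroxy-3-methyl-5-(trimethylsilyl)pent-2-en-4-yn-1-yl]-3-methylidene-5-{[(4R)-2,2,4-trimethyl-1,3-dioxolan-4-yl]methyl}oxolan-2-one | C=C1C(=O)O[C@@H](C[C@]2(C)COC(C)(C)O2)[C@@H]1[C@H](O)/C=C(C)\C#C[Si](C)(C)C | intermediate
21 | (1S,2Z)-3-methyl-1-[(2S,3R)-4-methylidene-5-oxo-2-{[(4R)-2,2,4-trimethyl-1,3-dioxolan-4-yl]methyl}oxolan-3-yl]-5-(trimethylsilyl)pent-2-en-4-yn-1-yl chloroacetate | C=C1C(=O)O[C@@H](C[C@]2(C)COC(C)(C)O2)[C@@H]1[C@@H](OC(=O)CCl)/C=C(C)\C#C[Si](C)(C)C | intermediate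
22 | (4S,5S)-4-[(1S,2Z)-1-hydroxy-3-methyl-5-(trimethylsilyl)pent-2-en-4-yn-1-yl]-3-methylidene-5-{[(4R)-2,2,4-trimethyl-1,3-dioxolan-4-yl]methyl}oxolan-2-one | C=C1C(=O)O[C@@H](C[C@]2(C)COC(C)(C)O2)[C@@H]1[C@@H](O)/C=C(C)\C#C[Si](C)(C)C | intermediate
23 | (4R,5S)-4-[(1S,2Z)-1-{[tert-butyl(dimethyl)silyl]oxy}-3-methyl-5-(trimethylsilyl)pent-2-en-4-yn-1-yl]-3-methylidene-5-{[(4R)-2,2,4-trimethyl-1,3-dioxolan-4-yl]methyl}oxolan-2-one | C=C1C(=O)O[C@@H](C[C@]2(C)COC(C)(C)O2)[C@@H]1[C@@H](O[Si](C)(C)C(C)(C)C)/C=C(C)\C#C[Si](C)(C)C | intermediate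
24 | (4R,5S)-4-[(1S,2Z)-1-{[tert-butyl(dimethyl)silyl]oxy}-3-methyl-5-(trimethylsilyl)pent-2-en-4-yn-1-yl]-5-[(2R)-2,3-dihydroxy-2-methylpropyl]-3-methylideneoxolan-2-one | C=C1C(=O)O[C@@H](C[C@@](C)(O)CO)[C@@H]1[C@@H](O[Si](C)(C)C(C)(C)C)/C=C(C)\C#C[Si](C)(C)C | intermediate
25 | (4R,5S)-4-[(1S,2Z)-1-{[tert-butyl(dimethyl)silyl]oxy}-5-iodo-3-methylpent-2-en-4-yn-1-yl]-5-[(2R)-2,3-dihydroxy-2-methylpropyl]-3-methylideneoxolan-2-one | C=C1C(=O)O[C@@H](C[C@@](C)(O)CO)[C@@H]1[C@@H](O[Si](C)(C)C(C)(C)C)/C=C(C)\C#CI | intermediate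
26 | (2R)-3-{(2S,3R)-3-[(1S,2Z)-1-{[tert-butyl(dimethyl)silyl]oxy}-5-iodo-3-methylpent-2-en-4-yn-1-yl]-4-methylidene-5-oxooxolan-2-yl}-2-hydroxy-2-methylpropanal | C=C1C(=O)O[C@@H](C[C@@](C)(O)C=O)[C@@H]1[C@@H](O[Si](C)(C)C(C)(C)C)/C=C(C)\C#CI | intermediate
27 | 6-O-TBS-1,10-dihydroxygermacra-4(Z),11(13)-dien-2-yn-12,8-olide (C1 epimers; other centres as in target) | C=C1C(=O)O[C@H]2C[C@@](C)(O)C(O)C#C/C(C)=C\[C@H](O[Si](C)(C)C(C)(C)C)[C@H]12 | intermediate
28 | 6-O-TBS-10-hydroxy-1-oxogermacra-4(Z),11(13)-dien-2-yn-12,8-olide | C=C1C(=O)O[C@H]2C[C@@](C)(O)C(=O)C#C/C(C)=C\[C@H](O[Si](C)(C)C(C)(C)C)[C@H]12 | intermediate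
29 | 6-O-TBS ether of the deacyl target | C=C1C(=O)O[C@H]2C[C@@]3(C)OC(=CC3=O)/C(C)=C\[C@H](O[Si](C)(C)C(C)(C)C)[C@H]12 | intermediate
30 | deacyl target (free C6 alcohol) | C=C1C(=O)O[C@H]2C[C@@]3(C)OC(=CC3=O)/C(C)=C\[C@H](O)[C@H]12 | intermediate
31 | angelic acid | C/C=C(/C)C(=O)O | starting material
32 | (2Z)-2-methylbut-2-en-1-ol | C/C=C(/C)CO | intermediate
33 | [(2S,3R)-2,3-dimethyloxiran-2-yl]methanol | OC[C@]1(C)O[C@@H]1C | intermediate
34 | (2R,3R)-2,3-dimethyloxirane-2-carboxylic acid | OC(=O)[C@]1(C)O[C@@H]1C | intermediate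
35 | (2R,3R)-2,3-dimethyloxirane-2-carboxylic 2,4,6-trichlorobenzoic anhydride | O=C(OC(=O)c1c(Cl)cc(Cl)cc1Cl)[C@]1(C)O[C@@H]1C | intermediate (not isolated)
36 | CNP0258430.3 | C=C1C(=O)O[C@H]2C[C@@]3(C)OC(=CC3=O)/C(C)=C\[C@H](OC(=O)[C@]3(C)O[C@@H]3C)[C@H]12 | target

**Totals**
Total step count: 26. Longest linear sequence: 21 steps (steps 1–9, 12–22, 26); side branches are steps 10–11 and 23–25.

**Three steps most likely to fail**

Step 12 (Barbier coupling). The C6 outcome is a chair-model prediction for this substrate, not a measured result, and conversion in the aqueous zinc medium may be poor. The adduct must also be kept away from base, because an alkoxide could translactonise onto O6. Any syn (1S) isomer formed is 22 itself and is pooled after step 14. Fallback: the route sets out from 14 and returns at 20. Borylation of 14 with bis(pinacolato)diboron and Pd2(dba)3 (cat.) in DMSO at 50 °C gives (5S)-3-[(pinacolatoboryl)methyl]-5-{[(4R)-2,2,4-trimethyl-1,3-dioxolan-4-yl]methyl}furan-2(5H)-one F1. Heating F1 with 18 in toluene at 80 °C (Sc(OTf)3, 10 mol %, if sluggish) is a true allylboration through a tight six-membered transition state, and aqueous work-up gives 20.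

Step 13 (Mitsunobu inversion). The carbinol is hindered and allylic and sits next to the methylene lactone, so elimination or phosphine addition may compete. Fallback: the route sets out from 20 and returns at 22, skipping 21. Dess–Martin oxidation of 20 gives the dienynone (4R,5S)-3-methylidene-4-[(2Z)-3-methyl-5-(trimethylsilyl)pent-2-en-4-ynoyl]-5-{[(4R)-2,2,4-trimethyl-1,3-dioxolan-4-yl]methyl}oxolan-2-one F2, kept strictly base-free because the C7 hydrogen is acidic. Reagent-controlled reduction with (S)-2-methyl-CBS-oxazaborolidine and catecholborane in toluene at −78 °C (alkenyl as the large group) should give the (1S) alcohol 22. The sense is checked by Mosher analysis, and the (R)-catalyst is used if it proves reversed. This path also converges any C6 epimer mixture from step 12.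

Step 19 (macrocyclisation). Closing a ten-membered enyne ring competes with oligomerisation, and the hydroxy aldehyde may be sluggish toward the chromium reagent. Fallback: the route sets out from 24 and returns at 27, skipping 25 and 26. Protodesilylation of 24 with AgNO3 (10 mol %) in acetone/H2O gives the terminal alkyne diol (4R,5S)-4-[(1S,2Z)-1-{[tert-butyl(dimethyl)silyl]oxy}-3-methylpent-2-en-4-yn-1-yl]-5-[(2R)-2,3-dihydroxy-2-methylpropyl]-3-methylideneoxolan-2-one F3. Parikh–Doering oxidation then gives the hydroxy aldehyde (2R)-3-{(2S,3R)-3-[(1S,2Z)-1-{[tert-butyl(dimethyl)silyl]oxy}-3-methylpent-2-en-4-yn-1-yl]-4-methylidene-5-oxooxolan-2-yl}-2-hydroxy-2-methylpropanal F4. The ring is closed by addition of the zinc acetylide generated in situ from the free alkyne (Zn(OTf)2, Et3N, toluene, 0.002 M, 40–60 °C), which needs neither the iodoalkyne nor chromium and gives 27.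

Further compounds
F1 | step 12 | (5S)-3-[(4,4,5,5-tetramethyl-1,3,2-dioxaborolan-2-yl)methyl]-5-{[(4R)-2,2,4-trimethyl-1,3-dioxolan-4-yl]methyl}furan-2(5H)-one | CC1(C)OB(CC2=C[C@H](C[C@]3(C)COC(C)(C)O3)OC2=O)OC1(C)C
F2 | step 13 | (4R,5S)-3-methylidene-4-[(2Z)-3-methyl-5-(trimethylsilyl)pent-2-en-4-ynoyl]-5-{[(4R)-2,2,4-trimethyl-1,3-dioxolan-4-yl]methyl}oxolan-2-one | C=C1C(=O)O[C@@H](C[C@]2(C)COC(C)(C)O2)[C@@H]1C(=O)/C=C(C)\C#C[Si](C)(C)C
F3 | step 19 | (4R,5S)-4-[(1S,2Z)-1-{[tert-butyl(dimethyl)silyl]oxy}-3-methylpent-2-en-4-yn-1-yl]-5-[(2R)-2,3-dihydroxy-2-methylpropyl]-3-methylideneoxolan-2-one | C=C1C(=O)O[C@@H](C[C@@](C)(O)CO)[C@@H]1[C@@H](O[Si](C)(C)C(C)(C)C)/C=C(C)\C#C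
F4 | step 19 | (2R)-3-{(2S,3R)-3-[(1S,2Z)-1-{[tert-butyl(dimethyl)silyl]oxy}-3-methylpent-2-en-4-yn-1-yl]-4-methylidene-5-oxooxolan-2-yl}-2-hydroxy-2-methylpropanal | C=C1C(=O)O[C@@H](C[C@@](C)(O)C=O)[C@@H]1[C@@H](O[Si](C)(C)C(C)(C)C)/C=C(C)\C#C
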